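I have no constants for these complexes, so I build one from the plateaus of two runs. Monday's run is the asked flask itself, followed so far, and Sunday's run has twice its incoming ligand.

the same everywhere: starting complex 0.42 M

| charge | incoming ligand | remark | time |
|---|---|---|---|
| Monday's | 0.252 M | the very flask that is asked about, followed so far |  |
| Sunday's | 0.50 M | run made earlier |  |
| flask | 0.252 M |  | 2.5 d |

| run | time / h | starting complex / % | complex with four exchanged / % |
|---|---|---|---|
| Monday's | 8.00 | 67.9 | 2.3 |
| Monday's | 15.0 | 70.1 | 1.8 |
| Monday's | 25.0 | 70.9 | 2.3 |
| Monday's | 30.0 | 70.6 | 2.7 |
| Sunday's | 3.00 | 53.1 | 6.0 |
| Sunday's | 8.00 | 55.5 | 9.5 |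
| Sunday's | 20.0 | 56.2 | 8.6 |
| Sunday's | 40.0 | 55.6 | 6.6 |

(scatter of a reading: 0.5 percentage points)

- the state of affairs at 2.5 d: stopped, and by what, or still going (all of the starting complex has reacted / forward and back rates have come level / the incoming ligand has run out first / it is still moving)
- part of the starting complex gone at 2.5 d
- the complex with four exchanged standing at 2.5 d, as a percentage of the starting complex charged
- the complex with one exchanged standing at 2.5 d, as a percentage of the starting complex charged
- the complex with three exchanged standing at 2.5 d, as a percentage of the starting complex charged

- the earlier runs were read with a standard deviation of 0.5 percentage points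
- the reaction counts as stopped when no species that holds the starting complex changes by six tenths of a point or more over the second half of the time

Let g be the fraction of the starting complex gone, averaged from 15.0 h on in Monday's run and from 8.00 h on in Sunday's run, and let e be the incoming ligand charged per starting complex. Monday's run gives g = 0.295 at e = 0.600, and Sunday's run gives g = 0.442 at e = 1.19.

Now I turn the question round. If the incoming ligand were the limiting reagent, with the same share taken per complex gone, g would rise in step with e, and Sunday's run would stand at 0.585. It stands lower, at 0.442. So I try a balance instead: g squared, over the fraction left times (e − g). Sunday's run gives 0.469 and Monday's run 0.403. I call this ratio, the constant of one imagined step from starting complex and incoming ligand to exchanged complex and leaving ligand, the plateau quotient. Sunday's quotient, solved for Monday's e, gives g = 0.308.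

In Monday's run the complex with four exchanged rises 0.9 percentage points from 15.0 h to 30.0 h, against a scatter of 0.71 points on a difference. Sunday's fall of 2.9 points is larger, and I can't read it away. Still, I commit to forward and back rates level, with g near 0.295.

The forecast says it is still moving: “the ligand appears used up, and slow redistribution continues”. It gives 29.5 % gone, with 3 % of the complex with four exchanged, 15.7 % of the complex with one exchanged and 10.8 % of the complex with three exchanged. On the state of the flask it differs from me.

The state of the flask at 2.5 d is this: forward and back rates have come level. It has 29.0 % gone, 2.76 % of the complex with four exchanged, 17.6 % of the complex with one exchanged and 3.88 % of the complex with three exchanged. Of the incoming ligand, 13 % stands unbound at 2.50 d.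

    complex with two exchanged + incoming ligand ⇌ leaving ligand + complex with three exchanged (K = 6.60, k = 0.0416 M⁻¹ min⁻¹)
    complex with three exchanged + incoming ligand ⇌ leaving ligand + complex with four exchanged (K = 4.60, k = 0.492 M⁻¹ min⁻¹)
    complex with four exchanged ⇌ isomer of the product (K = 0.370, k = 0.0298 min⁻¹)
    complex with one exchanged + incoming ligand ⇌ leaving ligand + complex with two exchanged (K = 1.40, k = 0.899 M⁻¹ min⁻¹)
    starting complex + incoming ligand ⇌ leaving ligand + complex with one exchanged (K = 1.60, k = 0.583 M⁻¹ min⁻¹)

In this flask the half-life of the starting complex by the forward rate of the first step, at the charges, is 0.079 h, far shorter than 2.5 d, and in the step from complex with three exchanged to complex with four exchanged the backward turnover is 98 % of the forward one. Sunday's plateau quotient 0.469, which gave 0.308 here, gives g = 0.117 for the neighbour flask at e = 0.150, and that neighbour flask loses 11.8 %.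

The data are calculated on assumed constants; scatter was added.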